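**Retrosynthetic overview** (core numbering: C1 OMe bridgehead, C2 carbinol, C3 OMe methine, C4 CH2, C5 allyl bridgehead, C6 Me methine, C7 aryl methine, C8 bridging ketone)
1. Feature: the five-membered ring C8–C1–C7–C6–C5 of the bicyclo[3.2.1]octan-8-one is a cyclopentanone with trans aryl (C7) and methyl (C6) on its β-carbons, a methoxy group on α-carbon C1 and an allyl-bearing quaternary α′-carbon C5. This is the print of a 2-methoxy divinyl ketone that has cyclised and then been allylated.
2. Last ring: C1–C2 is cut as an intramolecular aldol of the C1 enolate onto a C2 aldehyde, which closes the six-membered ring C1–C2–C3–C4–C5–C8.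
3. First ring (key): C6–C7 forms by 4π conrotatory closure and C5–allyl by capture of the oxyallyl cation. The methoxy group makes C1 the natural site for an outside nucleophile, so the allylsilane is tied to the C3 oxygen as an allyldimethylsilyl ether and can reach only C5. C3–OH is methylated afterwards.
4. The (1Z,4E)-dienone comes from a C1=C7 Horner–Wadsworth–Emmons olefination of 3,4,5-trimethoxybenzaldehyde. The C8–C1 bond comes from acylation of lithiated diethyl (methoxymethyl)phosphonate by an (E)-α-ethylidene-γ-lactone (C=O is C8, Cα is C5, CH2 is C4, OCH is C3, CH2O is C2).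
5. Ring order: cyclopentanone in step 8, then the six-membered ring of the bicycle in step 12.

Key step: step 8

Assumption: which antipode of the pybox ligand induces the required sense of conrotation cannot be derived on paper. Both antipodes of inda-pybox are equally available, and whichever furnishes that sense when paired with the (R)-configured C3 arm is the one used.

**Step 1**
Reactants: 1 (5R)-5-(hydroxymethyl)dihydrofuran-2(3H)-one
Product: 2 (5R)-5-[(tert-butyldimethylsilyloxy)methyl]dihydrofuran-2(3H)-one
Conditions: TBSCl, imidazole, DMF, 0 °C → rt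
Reagents that add atoms: tert-butyldimethylsilyl chloride, CC(C)(C)[Si](C)(C)Cl
Why: Standard imidazole-promoted silylation of a primary alcohol, which leaves the lactone and the C3 stereocentre (taken from the chiral pool) untouched.

**Step 2**
Reactants: 2 (5R)-5-[(tert-butyldimethylsilyloxy)methyl]dihydrofuran-2(3H)-one; 3 acetaldehyde
Product: 4 (5R)-5-[(tert-butyldimethylsilyloxy)methyl]-3-(1-hydroxyethyl)dihydrofuran-2(3H)-one (diastereomer mixture at the two new centres)
Conditions: LDA, THF, −78 °C; then 3, −78 °C; AcOH quench
Reagents that add atoms: none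
Why: Aldol addition of the lithium enolate of a γ-butyrolactone to an aldehyde is routine, and both new centres are destroyed in step 3, so the diastereomer mixture is carried on.

**Step 3**
Reactants: 4 (5R)-5-[(tert-butyldimethylsilyloxy)methyl]-3-(1-hydroxyethyl)dihydrofuran-2(3H)-one
Product: 6 (3E,5R)-5-[(tert-butyldimethylsilyloxy)methyl]-3-ethylidenedihydrofuran-2(3H)-one, via mesylate 5 (not isolated)
Conditions: MsCl, Et3N, CH2Cl2, 0 °C; then DBU, 0 °C → rt
Reagents that add atoms: methanesulfonyl chloride, CS(=O)(=O)Cl (its atoms are held only in 5)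
Why: Mesylation followed by base-induced E1cB elimination, the usual way to α-alkylidene lactones, should favour the more stable (E)-alkene with the methyl group away from the carbonyl; any (Z)-isomer is removed by chromatography and short exposure to DBU avoids drift of the alkene into the ring.

**Step 4**
Reactants: 7 triethyl phosphite; 8 chloromethyl methyl ether
Product: 9 diethyl (methoxymethyl)phosphonate
Conditions: neat, bath 100 → 150 °C, then distillation
Reagents that add atoms: none
Why: Michaelis–Arbuzov reaction of a reactive α-chloro ether with a trialkyl phosphite, driven by loss of chloroethane.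

**Step 5**
Reactants: 6 (3E,5R)-5-[(tert-butyldimethylsilyloxy)methyl]-3-ethylidenedihydrofuran-2(3H)-one; 9 diethyl (methoxymethyl)phosphonate
Product: 10 diethyl {(3E)-3-[(2R)-3-(tert-butyldimethylsilyloxy)-2-hydroxypropyl]-1-methoxy-2-oxopent-3-en-1-yl}phosphonate (epimers at the phosphonate carbon; may sit partly as its five-membered hemiketal)
Conditions: 9 (2.1 equiv), LDA (2.1 equiv), THF, −78 °C; then 6, −78 → −40 °C; AcOH quench
Reagents that add atoms: none
Why: Acylation of an α-lithiated phosphonate by a lactone (the standard β-ketophosphonate synthesis) proceeds by 1,2-addition and ring opening to the stabilised ketophosphonate anion, which resists a second addition, so the C8–C1 bond is formed and the C3 hydroxyl is set free without touching C3 or the (E)-alkene.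

**Step 6**
Reactants: 10 diethyl {(3E)-3-[(2R)-3-(tert-butyldimethylsilyloxy)-2-hydroxypropyl]-1-methoxy-2-oxopent-3-en-1-yl}phosphonate; 11 3,4,5-trimethoxybenzaldehyde
Product: 12 (1Z,4E)-4-[(2R)-3-(tert-butyldimethylsilyloxy)-2-hydroxypropyl]-2-methoxy-1-(3,4,5-trimethoxyphenyl)hexa-1,4-dien-3-one
Conditions: LiCl, DBU, MeCN, 0 °C → rt
Reagents that add atoms: none
Why: Horner–Wadsworth–Emmons olefination under Masamune–Roush conditions is mild enough for the free hydroxyl and the silyl ether, and reversible addition of the ketophosphonate anion to the aromatic aldehyde should lead to the more stable (1Z)-enol ether with aryl trans to the acyl group, any (1E)-isomer being separated.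

**Step 7**
Reactants: 12 (1Z,4E)-4-[(2R)-3-(tert-butyldimethylsilyloxy)-2-hydroxypropyl]-2-methoxy-1-(3,4,5-trimethoxyphenyl)hexa-1,4-dien-3-one; 13 allylchlorodimethylsilane
Product: 14 (1Z,4E)-4-[(2R)-2-(allyldimethylsilyloxy)-3-(tert-butyldimethylsilyloxy)propyl]-2-methoxy-1-(3,4,5-trimethoxyphenyl)hexa-1,4-dien-3-one
Conditions: imidazole, CH2Cl2, 0 °C; filtration through Et3N-deactivated silica
Reagents that add atoms: none
Why: Ordinary silylation of a secondary alcohol with a chlorosilane, placed directly before the key step because the allyldimethylsilyl ether is about as labile as a trimethylsilyl ether.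

**Step 8**
Reactants: 14 (1Z,4E)-4-[(2R)-2-(allyldimethylsilyloxy)-3-(tert-butyldimethylsilyloxy)propyl]-2-methoxy-1-(3,4,5-trimethoxyphenyl)hexa-1,4-dien-3-one
Product: 17 (2S,3S,4R,5RS)-2-allyl-2-[(2R)-3-(tert-butyldimethylsilyloxy)-2-hydroxypropyl]-5-methoxy-3-methyl-4-(3,4,5-trimethoxyphenyl)cyclopentan-1-one, via oxyallyl cation 15 (not isolated), via cyclic silyl enol ether 16 (not isolated)
Conditions: Sc(OTf)3 (20 mol %), inda-pybox (22 mol %, enantiomer chosen for the configuration of 17), 4 Å MS, CH2Cl2 (0.005 M), −20 °C → rt; then AcOH–THF–H2O, 0 °C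
Reagents that add atoms: none
Why: Proposed new method: the Sc(III)–pybox cation binds the C8 carbonyl and the C1 methoxy oxygen as a five-membered chelate, which holds the methoxyvinyl arm s-trans and gives the 3-oxidopentadienyl cation, whose thermal conrotatory 4π electrocyclisation forms C6–C7 and closes the ring C8–C1–C7–C6–C5 to oxyallyl cation 15. The allylsilane on the C3 oxygen then attacks C5 in SE2′ fashion through an eight-membered array (C5–C4–C3–O–Si–CH2–CH=CH2), the β-silyl cation collapses by passing silicon to the C8 enolate oxygen to give 16 and release the catalyst, and mild acid hydrolyses 16 to 17. The closest known reactions are the interrupted Nazarov cyclisation of simple dienones with external allylsilanes, the Sc–pybox-catalysed Nazarov cyclisation of 2-alkoxy dienones and the Lewis-acid-induced intramolecular allyl transfer in β-(allyldimethylsilyloxy) aldehydes, which runs through the same eight-membered array, but their combination on a 2-methoxy oxyallyl cation is untested. C6 and C7 come out trans because aryl and methyl both point outward in the (1Z,4E)-dienone and turn in the same sense, the absolute sense is imposed by the pybox pocket on the rigid chelate (a wrong-sense product would be a separable diastereomer because C3 is fixed), C5 is set by approach of the allyl terminus on the ring face anti to the adjacent C6 methyl, and C1 stays an epimer mixture that step 12 erases. The step needs capture at C5 and not at C1, although the methoxy group concentrates positive charge on C1 (oxocarbenium form) and an outside allylsilane would find C1 open on the face anti to the aryl group; the tether secures this because its terminus reaches C5 but could reach C1 only through a bridged ten-membered array, the metal on the methoxy oxygen shields C1 further, and high dilution suppresses transfer between molecules. It also needs capture to be faster than loss of the C7 or a C4 proton, which the non-basic medium (CH2Cl2, sieves, no amine) and the intramolecular nucleophile should favour.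

**Step 9**
Reactants: 17 (2S,3S,4R,5RS)-2-allyl-2-[(2R)-3-(tert-butyldimethylsilyloxy)-2-hydroxypropyl]-5-methoxy-3-methyl-4-(3,4,5-trimethoxyphenyl)cyclopentan-1-one
Product: 18 (2S,3S,4R,5RS)-2-allyl-2-[(2R)-3-(tert-butyldimethylsilyloxy)-2-methoxypropyl]-5-methoxy-3-methyl-4-(3,4,5-trimethoxyphenyl)cyclopentan-1-one
Conditions: MeOTf, 2,6-di-tert-butyl-4-methylpyridine, CH2Cl2, 0 °C → rt
Reagents that add atoms: methyl trifluoromethanesulfonate, COS(=O)(=O)C(F)(F)F
Why: O-Methylation with methyl triflate and a hindered pyridine, a non-basic etherification used for base-sensitive hydroxy ketones, avoids 1,2-migration of the neighbouring silyl group and enolate chemistry, and the open secondary alcohol should react faster than the crowded tertiary hydroxyl of the five-membered hemiketal with which it may equilibrate.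

**Step 10**
Reactants: 18 (2S,3S,4R,5RS)-2-allyl-2-[(2R)-3-(tert-butyldimethylsilyloxy)-2-methoxypropyl]-5-methoxy-3-methyl-4-(3,4,5-trimethoxyphenyl)cyclopentan-1-one
Product: 19 (2S,3S,4R,5RS)-2-allyl-2-[(2R)-3-hydroxy-2-methoxypropyl]-5-methoxy-3-methyl-4-(3,4,5-trimethoxyphenyl)cyclopentan-1-one
Conditions: HF·pyridine, pyridine, THF, 0 °C → rt
Reagents that add atoms: none
Why: Fluoride-driven cleavage of a primary silyl ether under mildly acidic conditions, to which ketone, alkene and aryl ethers are inert.

**Step 11**
Reactants: 19 (2S,3S,4R,5RS)-2-allyl-2-[(2R)-3-hydroxy-2-methoxypropyl]-5-methoxy-3-methyl-4-(3,4,5-trimethoxyphenyl)cyclopentan-1-one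
Product: 20 (2R)-3-[(1S,2S,3R,4RS)-1-allyl-4-methoxy-2-methyl-5-oxo-3-(3,4,5-trimethoxyphenyl)cyclopentyl]-2-methoxypropanal
Conditions: Dess–Martin periodinane, CH2Cl2, 0 °C → rt; used crude
Reagents that add atoms: none
Why: Dess–Martin oxidation of a primary alcohol stops at the aldehyde under nearly neutral conditions that should not epimerise the α-methoxy centre C3, and any six-membered hemiketal form of 19 drains through the open alcohol.

**Step 12**
Reactants: 20 (2R)-3-[(1S,2S,3R,4RS)-1-allyl-4-methoxy-2-methyl-5-oxo-3-(3,4,5-trimethoxyphenyl)cyclopentyl]-2-methoxypropanal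
Product: 21 (1R,2R,3R,5S,6S,7R)-5-allyl-2-hydroxy-1,3-dimethoxy-6-methyl-7-(3,4,5-trimethoxyphenyl)bicyclo[3.2.1]octan-8-one (target)
Conditions: MgBr2·OEt2, iPr2NEt, CH2Cl2, −20 → 0 °C; aq NH4Cl
Reagents that add atoms: none
Why: Intramolecular aldol addition (6-enolexo-exo-trig) by soft enolisation, in which Mg(II) chelated by the C8 carbonyl and C1 methoxy oxygens acidifies C1–H, the only enolisable position of the ketone, so both C1 epimers converge on one enolate; the C1–C2 bond can form only on the ring face that carries the C4 arm, which fixes C1, and the closed magnesium-bridged (Zimmerman–Traxler-type) transition state with the aldehyde oxygen held next to the enolate oxygen and C3–OMe equatorial puts the C2 hydroxyl axial, syn to the C8 bridge and cis to both methoxy groups, as in 21.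

**Compound list**
1 | (5R)-5-(hydroxymethyl)dihydrofuran-2(3H)-one | OC[C@H]1CCC(=O)O1 | starting material
2 | (5R)-5-[(tert-butyldimethylsilyloxy)methyl]dihydrofuran-2(3H)-one | CC(C)(C)[Si](C)(C)OC[C@H]1CCC(=O)O1 | intermediate
3 | acetaldehyde | CC=O | starting material
4 | (5R)-5-[(tert-butyldimethylsilyloxy)methyl]-3-(1-hydroxyethyl)dihydrofuran-2(3H)-one | CC(O)C1C[C@H](CO[Si](C)(C)C(C)(C)C)OC1=O | intermediate
5 | mesylate of 4 (not isolated) | CC(OS(C)(=O)=O)C1C[C@H](CO[Si](C)(C)C(C)(C)C)OC1=O | intermediate
6 | (3E,5R)-5-[(tert-butyldimethylsilyloxy)methyl]-3-ethylidenedihydrofuran-2(3H)-one | C/C=C1\C[C@H](CO[Si](C)(C)C(C)(C)C)OC1=O | intermediate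
7 | triethyl phosphite | CCOP(OCC)OCC | starting material
8 | chloromethyl methyl ether | COCCl | starting material
9 | diethyl (methoxymethyl)phosphonate | CCOP(=O)(COC)OCC | intermediate
10 | diethyl {(3E)-3-[(2R)-3-(tert-butyldimethylsilyloxy)-2-hydroxypropyl]-1-methoxy-2-oxopent-3-en-1-yl}phosphonate | C/C=C(\C[C@@H](O)CO[Si](C)(C)C(C)(C)C)C(=O)C(OC)P(=O)(OCC)OCC | intermediate
11 | 3,4,5-trimethoxybenzaldehyde | COc1cc(C=O)cc(OC)c1OC | starting material
12 | (1Z,4E)-4-[(2R)-3-(tert-butyldimethylsilyloxy)-2-hydroxypropyl]-2-methoxy-1-(3,4,5-trimethoxyphenyl)hexa-1,4-dien-3-one | C/C=C(\C[C@@H](O)CO[Si](C)(C)C(C)(C)C)C(=O)/C(OC)=C/c1cc(OC)c(OC)c(OC)c1 | intermediate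
13 | allylchlorodimethylsilane | C=CC[Si](C)(C)Cl | starting material
14 | (1Z,4E)-4-[(2R)-2-(allyldimethylsilyloxy)-3-(tert-butyldimethylsilyloxy)propyl]-2-methoxy-1-(3,4,5-trimethoxyphenyl)hexa-1,4-dien-3-one | C/C=C(\C[C@@H](O[Si](C)(C)CC=C)CO[Si](C)(C)C(C)(C)C)C(=O)/C(OC)=C/c1cc(OC)c(OC)c(OC)c1 | intermediate
15 | oxyallyl cation, drawn metal-free as C1 oxocarbenium / C8 oxide (not isolated) | C[O+]=C1C([O-])=C(C[C@@H](O[Si](C)(C)CC=C)CO[Si](C)(C)C(C)(C)C)[C@@H](C)[C@@H]1c2cc(OC)c(OC)c(OC)c2 | intermediate
16 | cyclic silyl enol ether with a C8–O–SiMe2–O–C3 bridge, C8=C1(OMe), allyl on C5 (not isolated) | C=CC[C@@]12C[C@H](CO[Si](C)(C)C(C)(C)C)O[Si](C)(C)OC1=C(OC)[C@@H](c3cc(OC)c(OC)c(OC)c3)[C@@H]2C | intermediate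
17 | (2S,3S,4R,5RS)-2-allyl-2-[(2R)-3-(tert-butyldimethylsilyloxy)-2-hydroxypropyl]-5-methoxy-3-methyl-4-(3,4,5-trimethoxyphenyl)cyclopentan-1-one | C=CC[C@@]1(C[C@@H](O)CO[Si](C)(C)C(C)(C)C)C(=O)C(OC)[C@@H](c2cc(OC)c(OC)c(OC)c2)[C@@H]1C | intermediate
18 | (2S,3S,4R,5RS)-2-allyl-2-[(2R)-3-(tert-butyldimethylsilyloxy)-2-methoxypropyl]-5-methoxy-3-methyl-4-(3,4,5-trimethoxyphenyl)cyclopentan-1-one | C=CC[C@@]1(C[C@@H](OC)CO[Si](C)(C)C(C)(C)C)C(=O)C(OC)[C@@H](c2cc(OC)c(OC)c(OC)c2)[C@@H]1C | intermediate
19 | (2S,3S,4R,5RS)-2-allyl-2-[(2R)-3-hydroxy-2-methoxypropyl]-5-methoxy-3-methyl-4-(3,4,5-trimethoxyphenyl)cyclopentan-1-one | C=CC[C@@]1(C[C@@H](OC)CO)C(=O)C(OC)[C@@H](c2cc(OC)c(OC)c(OC)c2)[C@@H]1C | intermediate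
20 | (2R)-3-[(1S,2S,3R,4RS)-1-allyl-4-methoxy-2-methyl-5-oxo-3-(3,4,5-trimethoxyphenyl)cyclopentyl]-2-methoxypropanal | C=CC[C@@]1(C[C@@H](OC)C=O)C(=O)C(OC)[C@@H](c2cc(OC)c(OC)c(OC)c2)[C@@H]1C | intermediate
21 | (1R,2R,3R,5S,6S,7R)-5-allyl-2-hydroxy-1,3-dimethoxy-6-methyl-7-(3,4,5-trimethoxyphenyl)bicyclo[3.2.1]octan-8-one | C=CC[C@@]12C[C@@H](OC)[C@@H](O)[C@@](OC)(C1=O)[C@@H](c1cc(OC)c(OC)c(OC)c1)[C@@H]2C | target

**Total step count:** 12. **Longest linear sequence:** 11 (steps 1–3 and 5–12; step 4 is a side branch).

**Steps most likely to fail**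

**Step 8 (proposed new method).** Three things may go wrong.
- The oxyallyl cation may lose the C7 or a C4 proton before the tethered allylsilane arrives, which is the ordinary eliminative termination.
- The β-silyl cation may close onto C1 in a formal [3+2] sense.
- The ligand may steer the conrotation only weakly.

The fallback splits the event into two known reactions and uses the bias of the methoxy group instead of opposing it.
- It sets out from 12. O-Methylation (MeOTf, 2,6-di-tert-butyl-4-methylpyridine, CH2Cl2) gives the methyl ether dienone F1.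
- A reductive Nazarov cyclisation (same Sc–pybox catalyst with the ligand enantiomer that gives F2, Et3SiH, CH2Cl2) should deliver hydride to the oxocarbenium carbon C1.
- After a non-acidic work-up this leaves the tetrasubstituted C5=C8 triethylsilyl enol ether F2, with C6 and C7 trans by the same conrotation.
- Palladium-catalysed Tsuji-type allylation of the enol silane (allyl methyl carbonate, Pd2(dba)3, phosphine, Bu4N Ph3SiF2, THF) then places allyl on C5 anti to the C6 methyl.
- The fallback comes back to the route at 18.

**Step 12.** The aldehyde may be attacked through an open transition state, with loss of facial control at C2. Soft enolisation may also take the aldehyde α-proton and erode C3.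

The fallback sets C2 by ketone reduction instead of by the aldol.
- It sets out from 20, which is cyclised with an amine base (DBU, CH2Cl2) without regard to C2. The product then contains the C2-epimeric carbinol F3.
- Dess–Martin oxidation of the carbinol mixture gives the 2,8-dione F4, which cannot enolise at C1 and keeps C3–OMe equatorial.
- L-Selectride (THF, −78 °C) should attack the C2 ketone from the equatorial direction, as bulky borohydrides do on cyclohexanones. The C8 ketone is shielded by two quaternary carbons.
- This gives the axial carbinol and comes back to the route at 21.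

**Step 5.** The strongly basic carbanion may add in a conjugate sense to the ethylidene lactone, take a γ-proton from its methyl group, or decay before acylation.

The fallback replaces the olefination by an aldol condensation.
- It sets out from 6. Methoxymethyllithium (from tributyl(methoxymethyl)stannane and n-BuLi, THF, −78 °C) adds once to the lactone carbonyl to give the methoxymethyl ketone F5.
- Claisen–Schmidt condensation of F5 with 11 (Ba(OH)2·8H2O, MeOH–THF, rt) gives the more stable (Z)-α-methoxy enone.
- The fallback comes back to the route at 12, by-passing 9 and 10.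

**Further compounds**
F1 | step 8 | (1Z,4E)-4-[(2R)-3-(tert-butyldimethylsilyloxy)-2-methoxypropyl]-2-methoxy-1-(3,4,5-trimethoxyphenyl)hexa-1,4-dien-3-one | C/C=C(\C[C@@H](OC)CO[Si](C)(C)C(C)(C)C)C(=O)/C(OC)=C/c1cc(OC)c(OC)c(OC)c1
F2 | step 8 | triethylsilyl enol ether (C5=C8) of the 2-methoxy-5-alkyl-4-methyl-3-arylcyclopentanone, C6/C7 trans, C1 epimers | CC[Si](CC)(CC)OC1=C(C[C@@H](OC)CO[Si](C)(C)C(C)(C)C)[C@@H](C)[C@H](c2cc(OC)c(OC)c(OC)c2)C1OC
F3 | step 12 | C2 epimer of 21 (equatorial 2-hydroxyl, all other centres as in 21) | C=CC[C@@]12C[C@@H](OC)[C@H](O)[C@@](OC)(C1=O)[C@@H](c1cc(OC)c(OC)c(OC)c1)[C@@H]2C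
F4 | step 12 | 5-allyl-1,3-dimethoxy-6-methyl-7-(3,4,5-trimethoxyphenyl)bicyclo[3.2.1]octane-2,8-dione (C1, C3, C5, C6, C7 arranged as in 21) | C=CC[C@@]12C[C@@H](OC)C(=O)[C@@](OC)(C1=O)[C@@H](c1cc(OC)c(OC)c(OC)c1)[C@@H]2C
F5 | step 5 | (3E)-3-[(2R)-3-(tert-butyldimethylsilyloxy)-2-hydroxypropyl]-1-methoxypent-3-en-2-one | C/C=C(\C[C@@H](O)CO[Si](C)(C)C(C)(C)C)C(=O)COC
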